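## The problem

The target 14 is an open-chain 8-O-4′ neolignan. A guaiacyl ring A carries the C7–C8–C9 glycerol chain, C8 is joined through oxygen to C4′ of the syringyl-type ring B (which also bears a 3-hydroxypropyl chain), and the ring A phenol is etherified by C2 of a second glycerol unit. No ring has to be closed. The work lies in building a chain with two aryl ethers at secondary carbons, one of them to a phenol oxygen flanked by two methoxy groups.

There are two stereocentres, C7 (S, benzylic carbinol) and C8 (R, aryloxy carbon), in the erythro (anti) relationship. The glyceryl C2 on ring A has two identical arms and is not stereogenic. C8 is the centre to set first: as an α-aryloxy centre it can steer a nucleophile onto a neighbouring C7 carbonyl (Felkin–Anh for addition to an aldehyde, chelation for reduction of a ketone). A pre-existing C7 carbinol, by contrast, gives little help in forming the hindered C8–O bond.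

Several features limit the choice of reagents. The C7 hydroxyl is a p-alkoxybenzylic alcohol that ionises under strong acid (epimerisation, solvolysis) and is open to hydrogenolysis. Ring B is electron-rich towards oxidants. Any C7 carbonyl intermediate has an acidic C8–H. Five hydroxyl groups must be told apart.

The feature that opens the route is the pattern at C8. It carries the ring B aryloxy oxygen, the C9 hydroxymethyl group and exactly one more carbon, C7. That is a 2-aryloxybut-3-en-1-ol with C7 masked as the vinyl CH, which is the branched adduct of a phenol to butadiene monoepoxide.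

## Retrosynthesis

**14 from 13 (no skeletal bond cut).** The five hydroxyl groups of 14 are unveiled from 13, in which C9 and the ring B chain are TBS ethers and the ring A glyceryl unit is an acetonide. All three groups fall to weak aqueous acid in one operation. Benzyl ethers were not used because hydrogenolysis would endanger the benzylic C7–O bond, and esters were not used because they would not survive the organometallic step before it.

**13 from 8 and 12 (ring A–C7 bond).** Cutting between ring A and C7 divides 13 into two halves of similar size: the aryl Grignard reagent 12 and the aldehyde 8, which has C8 as its only stereocentre. The neighbouring cuts are less attractive. A C7–C8 aldol cut would have to set both centres at once with no anchor. A late C8–O cut would require a hindered phenoxide to displace a leaving group at a secondary carbon next to a benzylic carbinol. The forward step must add the aryl group anti to the C8 aryloxy group (Felkin–Anh), giving 7S from 8R.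

**8 from 6 and 5 (C7 as a masked aldehyde).** The aldehyde carbon of 8 is the internal vinyl carbon of 6, released by ozonolysis with loss of one carbon. An alkene is a robust aldehyde surrogate, so the epimerisable aldehyde exists only immediately before use. Alkene 6 is the bis-silyl ether of diol 5, so both primary hydroxyls are protected in a single step.

**5 from 3 and 4 (C8–O bond, the key cut).** Cutting the ring B oxygen–C8 bond gives the achiral phenol 3 and racemic 2-vinyloxirane 4, a four-carbon feedstock. A palladium π-allyl route forms the hindered ether at a cationic allyl terminus and sets C8 in the same step, from a racemate, with catalyst control. The forward step must be branched-selective, enantioselective, and selective for the phenol over the aliphatic hydroxyl of 3. The chain hydroxyl of 3 is left free on purpose: it is far less acidic than the phenol, and this avoids silylating an alkanol selectively beside a phenol.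

**3 from 1 (terminal C–O bond of the chain).** The 3-hydroxypropyl chain comes from the allyl group of commercial 1 by anti-Markovnikov hydration (hydroboration–oxidation).

**11 from 9 and 10 (ring A oxygen–glyceryl C2 bond).** The aryl bromide 11, precursor of 12, is cut at the aryl ether into 4-bromo-2-methoxyphenol 9 and the cyclic glycerol acetonide 10. A Mitsunobu reaction joins them. The bromine is para to the ether oxygen and serves as the Grignard handle. The carbon that is inverted is not stereogenic.

## Roads not taken

**Alternative 1: quinone methide hydration at C7, glyceryl ether last.**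
- Cut: the C7–O bond, with the ring A glyceryl ether disconnected at the very end.
- Forward key step: Ag2O oxidises the free phenol of the C7-deoxy compound A1 to the p-quinone methide A2, and water adds at C7 to give the phenolic tetraol A3.
- Merits: it is biomimetic, needs almost no protecting groups late on, and introduces C7–OH without an organometallic reagent.
- Weak points:
  - The face selectivity of water addition to A2 rests only on the C8 substituents. For this class of quinone methide the erythro preference is known to be moderate and medium-dependent, so a separation of C7 epimers is built in.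
  - A1 must already contain the C8 aryl ether in enantiopure form, so the hard bond is not addressed by this key step.
  - The last step would alkylate the phenol of A3 with a secondary glyceryl electrophile in the presence of four free hydroxyls. A Mitsunobu reaction cannot distinguish them, and basic alkylation conditions can regenerate the quinone methide and scramble C7.
- Comparison: this road is better in protecting-group economy. The chosen plan offers a C7 centre set under a defined 1,2-induction model, and a glyceryl ether made early on the simple phenol 9, where chemoselectivity is not an issue.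

**Alternative 2: dynamic kinetic reduction of a racemic aryloxy keto ester.**
- Cut: the C7–H bond, with C8 left to epimerise.
- Forward key step: the racemic β-keto ester A4 (from a ring B phenoxide and the α-halo β-keto ester of ring A) is reduced with RuCl(p-cymene)(TsDPEN), HCO2H and Et3N to the erythro hydroxy ester A5. Ester reduction and deprotection follow.
- Merits: both stereocentres come from one catalytic step on a racemate. The hindered ether is made by a dependable SN2 reaction at a doubly activated carbon. No cryogenic organometallic chemistry is needed. The step count is comparable to or slightly below that of the chosen plan.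
- Weak points:
  - The anti-selective dynamic reduction must tolerate an α-aryloxy group much bulkier than the usual α-alkoxy or α-amido substituents.
  - The p-alkoxyaryl ketone is electron-rich and slow in transfer hydrogenation.
  - Errors at either centre come from the same step, so up to four isomers are possible.
  - The β-hydroxy ester must then be reduced without retro-aldol cleavage.
- Comparison: this road is as good in length and better in one respect, since C7 is under catalyst control and not substrate control. The chosen plan sets against it:
  - a C8 centre fixed by a step whose enantioselection does not depend on ring A;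
  - at most two diastereomers instead of four, correctable at C7 by oxidation and reduction;
  - a late, convergent union of two halves.

**Alternative 3: Felkin–Anh arylation of a desymmetrised aryloxy aldehyde.**
- Cut: the same ring A–C7 bond as in the chosen plan. The difference is the origin of C8.
- Forward key step: the prochiral diol A6 (from a ring B phenoxide and a 2-halomalonate, then reduction) is desymmetrised by enzymatic monoacylation. Silylation, deacylation and oxidation give the aldehyde A7, identical with 8. The ring A aryl magnesium bromide then adds to give A8, identical with 13.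
- Merits: the hindered ether is formed by a proven SN2 reaction, no precious metal is needed, and a desymmetrisation can in principle convert all material into one enantiomer.
- Weak points:
  - About six steps lead from the phenol to A7, against three in the chosen plan (etherification, silylation, ozonolysis).
  - The enantioselectivity of enzymatic acylation of a 2-aryloxypropane-1,3-diol with so bulky an aryl group is substrate-specific.
  - Acyl migration in the monoester erodes the enantiomeric purity.
  - The C7 addition carries exactly the same risk as in the chosen plan.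
- Comparison: this road is more certain in the C–O bond formation. The chosen plan is about three steps shorter and creates the C8–O bond and the C8 configuration in the same catalytic step, with no protecting-group shuffling.

Key step: step 2

Assumption: the phenolic OH of 1 is taken to consume one equivalent of 9-BBN as its borinate (with loss of H2), so 2 is drawn as the O,C-diborylated species; the outcome after oxidation is the same if the phenol stays free.

Assumption: the (R,R) ligand is taken to give the S alkenol 5, by analogy with the sense known for imide and oxygen pronucleophiles with this ligand family; the sense is to be confirmed on 5 (MTPA esters), and the equally available (S,S) ligand used if it proves opposite.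

## Route

Step 1
Reactants: 1 4-allyl-2,6-dimethoxyphenol
Product: 3 4-(3-hydroxypropyl)-2,6-dimethoxyphenol, via borane adduct 2 (not isolated)
Conditions: 9-BBN (2.5 equiv), THF, 0 °C to rt; then aq NaOH, 30% H2O2, 0 °C to rt
Reagents that add atoms: hydrogen peroxide, OO
Why: Hydroboration–oxidation: 9-BBN adds to the terminal alkene with anti-Markovnikov regioselectivity (the excess covers borylation of the phenol), and alkaline peroxide replaces boron by oxygen at the terminal carbon and frees the phenol. No stereocentre is formed.

Step 2
Reactants: 3 4-(3-hydroxypropyl)-2,6-dimethoxyphenol (1.2 equiv); 4 racemic 2-vinyloxirane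
Product: 5 (S)-2-[4-(3-hydroxypropyl)-2,6-dimethoxyphenoxy]but-3-en-1-ol
Conditions: Pd2(dba)3·CHCl3 (1.5 mol %), (R,R)-N,N'-(cyclohexane-1,2-diyl)bis[2-(diphenylphosphino)benzamide] (4.5 mol %), degassed CH2Cl2, rt, 4 added over several hours
Reagents that add atoms: none
Why: The zerovalent palladium–ligand complex ionises either enantiomer of 4 with inversion to a zwitterionic π-allylpalladium alkoxide; the two diastereomeric complexes interconvert by η3–η1–η3 slippage through the unsubstituted CH2 terminus faster than they are captured, so the racemate funnels into one product (dynamic kinetic asymmetric transformation under Curtin–Hammett control). The pendant alkoxide deprotonates the phenol of 3 (pKa near 10, against about 16 for the alkanol groups present), and the phenoxide, held by a hydrogen bond to the new hydroxyl, attacks the adjacent internal allyl carbon, which forms the C8–O bond and gives the branched 1,2-adduct and not the linear 1,4-ether. The closest known reaction type is the palladium-catalysed asymmetric allylic etherification of butadiene monoepoxide with phenols and boron-assisted alcohols using this diamide–bisphosphine ligand class. No ring is closed. The single new stereocentre, C8, is controlled by the ligand, whose chiral pocket decides which diastereomeric π-allyl complex is attacked; the (R,R) enantiomer is chosen to deliver the S alkenol, which becomes R at C8 of 14 once the vinyl carbon is C7. The step needs branched regioselectivity (secured by the internal delivery and the greater positive charge at the substituted terminus), chemoselectivity for the phenol over aliphatic hydroxyls (secured by acidity, since alkanols do not add without a boron co-catalyst and the product itself carries one), and suppression of oligomerisation through the product alkoxide (secured by slow addition of 4 to an excess of 3, the surplus of which is removed by a dilute base wash). The flanking methoxy groups should be tolerated because the phenoxide attacks a cationic allyl terminus in an early transition state and not a saturated secondary carbon.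

Step 3
Reactants: 5 (S)-2-[4-(3-hydroxypropyl)-2,6-dimethoxyphenoxy]but-3-en-1-ol
Product: 6 (S)-1-(tert-butyldimethylsilyloxy)-2-{4-[3-(tert-butyldimethylsilyloxy)propyl]-2,6-dimethoxyphenoxy}but-3-ene
Conditions: TBSCl (2.5 equiv), imidazole (5 equiv), DMF, 0 °C to rt
Reagents that add atoms: tert-butyldimethylsilyl chloride, CC(C)(C)[Si](C)(C)Cl
Why: Standard imidazole-promoted silylation of two unhindered primary alcohols; the allylic aryl ether stereocentre is not involved.

Step 4
Reactants: 6 (S)-1-(tert-butyldimethylsilyloxy)-2-{4-[3-(tert-butyldimethylsilyloxy)propyl]-2,6-dimethoxyphenoxy}but-3-ene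
Product: 8 (R)-3-(tert-butyldimethylsilyloxy)-2-{4-[3-(tert-butyldimethylsilyloxy)propyl]-2,6-dimethoxyphenoxy}propanal, via ozonide 7 (not isolated)
Conditions: O3, CH2Cl2, −78 °C (Sudan Red 7B end point); then PPh3, −78 °C to rt; used crude
Reagents that add atoms: ozone, O=[O+][O-]
Why: Ozonolysis by the Criegee mechanism (cycloaddition, cycloreversion, recombination to the 1,2,4-trioxolane) followed by reductive cleavage; the monosubstituted alkene reacts far faster than the arene, and the dye marks the end point before ring B is attacked. C8 is untouched (the descriptor changes from S to R only because the priorities change), and the aldehyde is used at once to avoid epimerisation.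

Step 5
Reactants: 9 4-bromo-2-methoxyphenol; 10 2,2-dimethyl-1,3-dioxan-5-ol
Product: 11 5-(4-bromo-2-methoxyphenoxy)-2,2-dimethyl-1,3-dioxane
Conditions: PPh3, DIAD, THF, 0 °C to 40 °C
Reagents that add atoms: none
Why: Mitsunobu etherification: the phenol is acidic enough to protonate the betaine, and the activated secondary carbinol of 10 is displaced by phenoxide with inversion, which has no consequence at this non-stereogenic carbon. The acetonide and the aryl bromide are inert.

Step 6
Reactants: 11 5-(4-bromo-2-methoxyphenoxy)-2,2-dimethyl-1,3-dioxane (1.5 equiv); 8 (R)-3-(tert-butyldimethylsilyloxy)-2-{4-[3-(tert-butyldimethylsilyloxy)propyl]-2,6-dimethoxyphenoxy}propanal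
Product: 13 (1S,2R)-3-(tert-butyldimethylsilyloxy)-2-{4-[3-(tert-butyldimethylsilyloxy)propyl]-2,6-dimethoxyphenoxy}-1-[4-(2,2-dimethyl-1,3-dioxan-5-yloxy)-3-methoxyphenyl]propan-1-ol (7S,8R erythro), via aryl Grignard reagent 12 (not isolated)
Conditions: 11, Mg turnings, cat. I2, THF, 50 °C; then 8, THF, −78 °C to −40 °C; sat. aq NH4Cl
Reagents that add atoms: none
Why: Grignard addition to an α-aryloxy aldehyde under polar Felkin–Anh control: the C8–OAr bond lies anti to the incoming aryl group, which passes the C8 hydrogen and not the CH2OTBS group, so the 8R aldehyde should give the 7S (anti, erythro) carbinol. Chelation is disfavoured because the aryloxy oxygen is a weak, hindered donor, the C9 oxygen carries a bulky silyl group, and THF saturates magnesium.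

Step 7
Reactants: 13 (1S,2R)-3-(tert-butyldimethylsilyloxy)-2-{4-[3-(tert-butyldimethylsilyloxy)propyl]-2,6-dimethoxyphenoxy}-1-[4-(2,2-dimethyl-1,3-dioxan-5-yloxy)-3-methoxyphenyl]propan-1-ol
Product: 14 (1S,2R)-1-[4-(1,3-dihydroxypropan-2-yloxy)-3-methoxyphenyl]-2-[4-(3-hydroxypropyl)-2,6-dimethoxyphenoxy]propane-1,3-diol (CNP0324330.1)
Conditions: AcOH/THF/H2O (3:1:1), rt to 35 °C
Reagents that add atoms: none
Why: Acid-catalysed hydrolysis of the two primary TBS ethers and of the six-membered acetonide in one operation. Acetic acid is too weak to ionise the C7 benzylic alcohol at this temperature, so C7 and C8 should be carried through unchanged.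

## Compound list

1 | 4-allyl-2,6-dimethoxyphenol | C=CCc1cc(OC)c(O)c(OC)c1 | starting material
2 | 9-[3-(4-{(9-borabicyclo[3.3.1]nonan-9-yl)oxy}-3,5-dimethoxyphenyl)propyl]-9-borabicyclo[3.3.1]nonane (borane adduct) | COc1cc(CCCB2C3CCCC2CCC3)cc(OC)c1OB1C2CCCC1CCC2 | intermediate (not isolated)
3 | 4-(3-hydroxypropyl)-2,6-dimethoxyphenol | COc1cc(CCCO)cc(OC)c1O | intermediate
4 | racemic 2-vinyloxirane (butadiene monoepoxide) | C=CC1CO1 | starting material
5 | (S)-2-[4-(3-hydroxypropyl)-2,6-dimethoxyphenoxy]but-3-en-1-ol | C=C[C@@H](CO)Oc1c(OC)cc(CCCO)cc1OC | intermediate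
6 | (S)-1-(tert-butyldimethylsilyloxy)-2-{4-[3-(tert-butyldimethylsilyloxy)propyl]-2,6-dimethoxyphenoxy}but-3-ene | C=C[C@@H](CO[Si](C)(C)C(C)(C)C)Oc1c(OC)cc(CCCO[Si](C)(C)C(C)(C)C)cc1OC | intermediate
7 | 3-[(R)-2-(tert-butyldimethylsilyloxy)-1-{4-[3-(tert-butyldimethylsilyloxy)propyl]-2,6-dimethoxyphenoxy}ethyl]-1,2,4-trioxolane (ozonide, both configurations at the ring carbon) | C1(OCOO1)[C@@H](CO[Si](C)(C)C(C)(C)C)Oc1c(OC)cc(CCCO[Si](C)(C)C(C)(C)C)cc1OC | intermediate (not isolated)
8 | (R)-3-(tert-butyldimethylsilyloxy)-2-{4-[3-(tert-butyldimethylsilyloxy)propyl]-2,6-dimethoxyphenoxy}propanal | O=C[C@@H](CO[Si](C)(C)C(C)(C)C)Oc1c(OC)cc(CCCO[Si](C)(C)C(C)(C)C)cc1OC | intermediate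
9 | 4-bromo-2-methoxyphenol | COc1cc(Br)ccc1O | starting material
10 | 2,2-dimethyl-1,3-dioxan-5-ol | CC1(C)OCC(O)CO1 | starting material
11 | 5-(4-bromo-2-methoxyphenoxy)-2,2-dimethyl-1,3-dioxane | COc1cc(Br)ccc1OC1COC(C)(C)OC1 | intermediate
12 | [4-(2,2-dimethyl-1,3-dioxan-5-yloxy)-3-methoxyphenyl]magnesium bromide | COc1cc([Mg]Br)ccc1OC1COC(C)(C)OC1 | intermediate (not isolated)
13 | (1S,2R)-3-(tert-butyldimethylsilyloxy)-2-{4-[3-(tert-butyldimethylsilyloxy)propyl]-2,6-dimethoxyphenoxy}-1-[4-(2,2-dimethyl-1,3-dioxan-5-yloxy)-3-methoxyphenyl]propan-1-ol | COc1cc([C@H](O)[C@@H](CO[Si](C)(C)C(C)(C)C)Oc2c(OC)cc(CCCO[Si](C)(C)C(C)(C)C)cc2OC)ccc1OC1COC(C)(C)OC1 | intermediate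
14 | (1S,2R)-1-[4-(1,3-dihydroxypropan-2-yloxy)-3-methoxyphenyl]-2-[4-(3-hydroxypropyl)-2,6-dimethoxyphenoxy]propane-1,3-diol | COc1cc([C@H](O)[C@@H](CO)Oc2c(OC)cc(CCCO)cc2OC)ccc1OC(CO)CO | target

## Step count and least certain steps

Total step count: 7. Longest linear sequence: 6 steps (steps 1, 2, 3, 4, 6, 7 from 1 to 14). The ring A arm is one step (step 5).

**Step 2 (key step).** The most likely failure is slow capture of the π-allyl complex by the doubly ortho-substituted phenoxide. This would let the alkoxide of the product attack a second π-allyl unit (oligomerisation). Attack outside the hydrogen-bonded delivery path would erode the branched-to-linear ratio and the enantioselectivity.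

The fallback forms the same C8–O bond by a Mitsunobu inversion on a chiral-pool hydroxy ester. It sets out from 1 and returns at 8.
- Commercial methyl (S)-2,2-dimethyl-1,3-dioxolane-4-carboxylate F1 is hydrolysed with aqueous AcOH to methyl (S)-2,3-dihydroxypropanoate F2.
- F2 is silylated at the primary hydroxyl (TBSCl, imidazole, CH2Cl2, 0 °C) to methyl (S)-3-(tert-butyldimethylsilyloxy)-2-hydroxypropanoate F3.
- A Mitsunobu reaction of F3 with 1 (PPh3, DIAD, THF) proceeds with inversion to methyl (R)-2-(4-allyl-2,6-dimethoxyphenoxy)-3-(tert-butyldimethylsilyloxy)propanoate F4. This reaction type is well established for 2,6-dimethoxyphenols with α-hydroxy esters.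
- Hydroboration of the allyl group with 9-BBN gives the borane adduct F5, which is oxidised with NaBO3·4H2O (mild enough to spare the ester) to methyl (R)-3-(tert-butyldimethylsilyloxy)-2-[4-(3-hydroxypropyl)-2,6-dimethoxyphenoxy]propanoate F6.
- Silylation gives the bis-silyl ester F7, and i-Bu2AlH in CH2Cl2 at −78 °C gives aldehyde 8.

**Step 6.** Two processes threaten this step. The first is poor facial selectivity, if magnesium bridges the carbonyl oxygen and the ether oxygens of ring B and chelation control competes with the Felkin–Anh pathway. The second is enolisation of the aldehyde by the basic Grignard reagent, which would epimerise C8.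

The fallback replaces substrate-controlled addition by oxidation and chelation-controlled reduction. It sets out from 13 obtained in admixture with its C7 epimer, the (1R,2R) threo carbinol F8, and returns at 13. The mixture is taken by Dess–Martin oxidation (NaHCO3 buffer) to the (R)-aryl ketone F9. F9 is reduced with Zn(BH4)2 in Et2O at low temperature, where hydride delivery to the zinc chelate of the carbonyl and the C8 aryloxy oxygen should favour the anti (erythro) carbinol 13.

**Step 4.** Over-oxidation of the electron-rich ring B by ozone is possible once the alkene is consumed. The α-aryloxy aldehyde may also lose configuration during isolation.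

The fallback separates the oxidation into two mild stages. It sets out from 6 and returns at 8. Dihydroxylation with OsO4 (cat.) and N-methylmorpholine N-oxide in acetone/H2O gives the diol F10 (both configurations at the new carbinol). Cleavage with NaIO4 on silica gel in CH2Cl2 under neutral conditions gives 8.

**Step 7.** Ionisation of the C7 benzylic alcohol (epimerisation or acetate formation) could compete if hydrolysis of the silyl ethers is slow and forcing is needed.

The fallback changes the protecting-group plan so that the last step needs fluoride only. It sets out from 11 and returns at 14.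
- The acetonide of 11 is hydrolysed (aq HCl, MeOH) to 2-(4-bromo-2-methoxyphenoxy)propane-1,3-diol F11.
- F11 is silylated (TBSCl, imidazole) to the bis-silyl ether F12.
- F12 is converted with Mg in THF to the aryl Grignard reagent F13, which adds to 8 as in step 6 to give the tetrakis-silyl erythro adduct F14.
- Bu4NF in THF at 0 °C to rt removes all four silyl groups without acid and gives 14.

## Further compounds

F1 | step 2 | methyl (S)-2,2-dimethyl-1,3-dioxolane-4-carboxylate (purchased) | COC(=O)[C@@H]1COC(C)(C)O1
F2 | step 2 | methyl (S)-2,3-dihydroxypropanoate | COC(=O)[C@@H](O)CO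
F3 | step 2 | methyl (S)-3-(tert-butyldimethylsilyloxy)-2-hydroxypropanoate | COC(=O)[C@@H](O)CO[Si](C)(C)C(C)(C)C
F4 | step 2 | methyl (R)-2-(4-allyl-2,6-dimethoxyphenoxy)-3-(tert-butyldimethylsilyloxy)propanoate | COC(=O)[C@@H](CO[Si](C)(C)C(C)(C)C)Oc1c(OC)cc(CC=C)cc1OC
F5 | step 2 | methyl (R)-2-{4-[3-(9-borabicyclo[3.3.1]nonan-9-yl)propyl]-2,6-dimethoxyphenoxy}-3-(tert-butyldimethylsilyloxy)propanoate (borane adduct, not isolated) | COC(=O)[C@@H](CO[Si](C)(C)C(C)(C)C)Oc1c(OC)cc(CCCB2C3CCCC2CCC3)cc1OC
F6 | step 2 | methyl (R)-3-(tert-butyldimethylsilyloxy)-2-[4-(3-hydroxypropyl)-2,6-dimethoxyphenoxy]propanoate | COC(=O)[C@@H](CO[Si](C)(C)C(C)(C)C)Oc1c(OC)cc(CCCO)cc1OC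
F7 | step 2 | methyl (R)-3-(tert-butyldimethylsilyloxy)-2-{4-[3-(tert-butyldimethylsilyloxy)propyl]-2,6-dimethoxyphenoxy}propanoate | COC(=O)[C@@H](CO[Si](C)(C)C(C)(C)C)Oc1c(OC)cc(CCCO[Si](C)(C)C(C)(C)C)cc1OC
F8 | step 6 | (1R,2R)-3-(tert-butyldimethylsilyloxy)-2-{4-[3-(tert-butyldimethylsilyloxy)propyl]-2,6-dimethoxyphenoxy}-1-[4-(2,2-dimethyl-1,3-dioxan-5-yloxy)-3-methoxyphenyl]propan-1-ol (threo C7 epimer of 13) | COc1cc([C@@H](O)[C@@H](CO[Si](C)(C)C(C)(C)C)Oc2c(OC)cc(CCCO[Si](C)(C)C(C)(C)C)cc2OC)ccc1OC1COC(C)(C)OC1
F9 | step 6 | (R)-3-(tert-butyldimethylsilyloxy)-2-{4-[3-(tert-butyldimethylsilyloxy)propyl]-2,6-dimethoxyphenoxy}-1-[4-(2,2-dimethyl-1,3-dioxan-5-yloxy)-3-methoxyphenyl]propan-1-one | COc1cc(C(=O)[C@@H](CO[Si](C)(C)C(C)(C)C)Oc2c(OC)cc(CCCO[Si](C)(C)C(C)(C)C)cc2OC)ccc1OC1COC(C)(C)OC1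
F10 | step 4 | (3R)-4-(tert-butyldimethylsilyloxy)-3-{4-[3-(tert-butyldimethylsilyloxy)propyl]-2,6-dimethoxyphenoxy}butane-1,2-diol (both configurations at C2) | OCC(O)[C@@H](CO[Si](C)(C)C(C)(C)C)Oc1c(OC)cc(CCCO[Si](C)(C)C(C)(C)C)cc1OC
F11 | step 7 | 2-(4-bromo-2-methoxyphenoxy)propane-1,3-diol | COc1cc(Br)ccc1OC(CO)CO
F12 | step 7 | 4-bromo-1-{[1,3-bis(tert-butyldimethylsilyloxy)propan-2-yl]oxy}-2-methoxybenzene | COc1cc(Br)ccc1OC(CO[Si](C)(C)C(C)(C)C)CO[Si](C)(C)C(C)(C)C
F13 | step 7 | (4-{[1,3-bis(tert-butyldimethylsilyloxy)propan-2-yl]oxy}-3-methoxyphenyl)magnesium bromide (not isolated) | COc1cc([Mg]Br)ccc1OC(CO[Si](C)(C)C(C)(C)C)CO[Si](C)(C)C(C)(C)C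
F14 | step 7 | (1S,2R)-1-(4-{[1,3-bis(tert-butyldimethylsilyloxy)propan-2-yl]oxy}-3-methoxyphenyl)-3-(tert-butyldimethylsilyloxy)-2-{4-[3-(tert-butyldimethylsilyloxy)propyl]-2,6-dimethoxyphenoxy}propan-1-ol | COc1cc([C@H](O)[C@@H](CO[Si](C)(C)C(C)(C)C)Oc2c(OC)cc(CCCO[Si](C)(C)C(C)(C)C)cc2OC)ccc1OC(CO[Si](C)(C)C(C)(C)C)CO[Si](C)(C)C(C)(C)C
A1 | alternative 1 | (S)-3-(4-hydroxy-3-methoxyphenyl)-2-[4-(3-hydroxypropyl)-2,6-dimethoxyphenoxy]propan-1-ol | COc1cc(C[C@@H](CO)Oc2c(OC)cc(CCCO)cc2OC)ccc1O
A2 | alternative 1 | p-quinone methide of A1 (4-alkylidene-2-methoxycyclohexa-2,5-dien-1-one) | COC1=CC(=C[C@@H](CO)Oc2c(OC)cc(CCCO)cc2OC)C=CC1=O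
A3 | alternative 1 | (1S,2R)-1-(4-hydroxy-3-methoxyphenyl)-2-[4-(3-hydroxypropyl)-2,6-dimethoxyphenoxy]propane-1,3-diol (erythro phenolic tetraol) | COc1cc([C@H](O)[C@@H](CO)Oc2c(OC)cc(CCCO)cc2OC)ccc1O
A4 | alternative 2 | racemic ethyl 2-{4-[3-(tert-butyldimethylsilyloxy)propyl]-2,6-dimethoxyphenoxy}-3-[4-(2,2-dimethyl-1,3-dioxan-5-yloxy)-3-methoxyphenyl]-3-oxopropanoate | CCOC(=O)C(Oc1c(OC)cc(CCCO[Si](C)(C)C(C)(C)C)cc1OC)C(=O)c1ccc(OC2COC(C)(C)OC2)c(OC)c1
A5 | alternative 2 | ethyl (2S,3S)-2-{4-[3-(tert-butyldimethylsilyloxy)propyl]-2,6-dimethoxyphenoxy}-3-[4-(2,2-dimethyl-1,3-dioxan-5-yloxy)-3-methoxyphenyl]-3-hydroxypropanoate (erythro) | COc1cc([C@H](O)[C@@H](C(=O)OCC)Oc2c(OC)cc(CCCO[Si](C)(C)C(C)(C)C)cc2OC)ccc1OC1COC(C)(C)OC1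
A6 | alternative 3 | 2-{4-[3-(tert-butyldimethylsilyloxy)propyl]-2,6-dimethoxyphenoxy}propane-1,3-diol (prochiral) | COc1cc(CCCO[Si](C)(C)C(C)(C)C)cc(OC)c1OC(CO)CO
A7 | alternative 3 | (R)-3-(tert-butyldimethylsilyloxy)-2-{4-[3-(tert-butyldimethylsilyloxy)propyl]-2,6-dimethoxyphenoxy}propanal (identical with 8) | O=C[C@@H](CO[Si](C)(C)C(C)(C)C)Oc1c(OC)cc(CCCO[Si](C)(C)C(C)(C)C)cc1OC
A8 | alternative 3 | (1S,2R)-3-(tert-butyldimethylsilyloxy)-2-{4-[3-(tert-butyldimethylsilyloxy)propyl]-2,6-dimethoxyphenoxy}-1-[4-(2,2-dimethyl-1,3-dioxan-5-yloxy)-3-methoxyphenyl]propan-1-ol (identical with 13) | COc1cc([C@H](O)[C@@H](CO[Si](C)(C)C(C)(C)C)Oc2c(OC)cc(CCCO[Si](C)(C)C(C)(C)C)cc2OC)ccc1OC1COC(C)(C)OC1
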